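The route rests on disconnecting both C–CH3 bonds of the tertiary carbinol carbon C(CH3)2OH that ends the E-butenyl side chain on C3 of the benzene ring (ortho to the C4 oxygen): two identical methyl groups on a hydroxyl-bearing carbon mark a former ester carbonyl. In one operation a methylcerium reagent adds twice to the ester of an E ortho-silyloxy cinnamate, methyl (E)-3-[5-bromo-2-(tert-butyldimethylsilyloxy)phenyl]acrylate, whose C1 arm is still a bromide. A later Heck reaction installs the C1 methyl acrylate, and the phenol, freed last, is acylated with (S)-3-acetoxybutanoic acid, which carries the only stereocentre from (S)-3-hydroxybutanoic acid.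

Key step: step 3

Remark: (S)-3-hydroxybutanoic acid is taken as a purchasable enantiopure material. Ring positions are numbered as in the target (C1 acrylate arm, C3 butenyl arm, C4 acyloxy oxygen). The stereocentre of the target is (S).

Step 1
Reactants: 1 5-bromosalicylaldehyde (5-bromo-2-hydroxybenzaldehyde); 2 tert-butyldimethylsilyl chloride
Product: 3 5-bromo-2-(tert-butyldimethylsilyloxy)benzaldehyde
Conditions: TBSCl (1.2 equiv), imidazole (2.5 equiv), DMF, 0 °C → rt
Reagents that add atoms: tert-butyldimethylsilyl chloride 2, CC(C)(C)[Si](C)(C)Cl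
Why: Silylation of a phenol with a silyl chloride and imidazole is routine, and it removes the acidic OH that would otherwise consume ylide and methyl reagent and could lactonise a cinnamate to a coumarin.

Step 2
Reactants: 3 5-bromo-2-(tert-butyldimethylsilyloxy)benzaldehyde; 4 methyl (triphenylphosphoranylidene)acetate
Product: 5 methyl (E)-3-[5-bromo-2-(tert-butyldimethylsilyloxy)phenyl]acrylate
Conditions: Ph3P=CHCO2Me (1.2 equiv), toluene, 60 °C
Reagents that add atoms: methyl (triphenylphosphoranylidene)acetate 4, COC(=O)C=P(c1ccccc1)(c1ccccc1)c1ccccc1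
Why: Wittig olefination of an aromatic aldehyde with an ester-stabilised ylide is reliably E-selective, so the alkene geometry of the later C3 side chain is set here.

Step 3
Reactants: 5 methyl (E)-3-[5-bromo-2-(tert-butyldimethylsilyloxy)phenyl]acrylate; 6 methylmagnesium bromide
Product: 8 (E)-4-[5-bromo-2-(tert-butyldimethylsilyloxy)phenyl]-2-methylbut-3-en-2-ol, via E-arylbutenone 7 (not isolated)
Conditions: CeCl3 (anhydrous, 3.5 equiv), MeMgBr (3.5 equiv), THF, −78 °C, 1 h; then 5, −78 → 0 °C; sat. aq NH4Cl
Reagents that add atoms: methylmagnesium bromide 6, C[Mg]Br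
Why: MeMgBr and anhydrous CeCl3 give a methylcerium reagent that adds to the ester carbonyl of 5 in a 1,2-sense; the tetrahedral adduct expels methoxide to give the E-arylbutenone 7, which is a better electrophile than 5 and takes the second methyl group at its carbonyl carbon, so both C–CH3 bonds of the carbinol form in one flask and the alkoxide is protonated on mild NH4Cl work-up. The closest known reaction type is the twofold Grignard or organocerium addition to esters that delivers tertiary alcohols, here in its cinnamate variant giving a 2-methyl-4-arylbut-3-en-2-ol. No ring is closed and no stereocentre is created; the E geometry comes from step 2 and persists because the C=C bond is a bystander. The selectivity needed is carbonyl (1,2) over conjugate (1,4) addition and over enolisation of 7, and it is secured by the oxophilic, weakly basic cerium reagent at low temperature. Chemoselectivity rests on the substrate design: 5 holds a single ester because the C1 arm is still a bromide, and neither the aryl bromide (no halogen–metal exchange with a methyl reagent between −78 and 0 °C) nor the hindered aryl silyl ether should react.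

Step 4
Reactants: 8 (E)-4-[5-bromo-2-(tert-butyldimethylsilyloxy)phenyl]-2-methylbut-3-en-2-ol; 9 methyl acrylate
Product: 10 methyl (E)-3-[4-(tert-butyldimethylsilyloxy)-3-[(E)-3-hydroxy-3-methylbut-1-enyl]phenyl]acrylate
Conditions: methyl acrylate (2 equiv), Pd2(dba)3 (2 mol%), [HP(t-Bu)3]BF4 (8 mol%), Cy2NMe (1.5 equiv), dioxane, rt → 50 °C
Reagents that add atoms: methyl acrylate 9, COC(=O)C=C
Why: Mizoroki–Heck reaction, in which oxidative addition of the aryl bromide to zerovalent palladium carrying the bulky electron-rich P(t-Bu)3, syn-insertion of the acrylate and syn-β-hydride elimination give the E-cinnamate under conditions mild enough to spare the silyl ether and the tertiary allylic alcohol, while the internal styrenyl alkene of 8 is too hindered to compete with the terminal acrylate.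

Step 5
Reactants: 10 methyl (E)-3-[4-(tert-butyldimethylsilyloxy)-3-[(E)-3-hydroxy-3-methylbut-1-enyl]phenyl]acrylate
Product: 11 methyl (E)-3-[4-hydroxy-3-[(E)-3-hydroxy-3-methylbut-1-enyl]phenyl]acrylate
Conditions: TBAF (1.1 equiv), AcOH (1.1 equiv), THF, 0 °C; pH 7 phosphate buffer work-up
Reagents that add atoms: none
Why: Fluoride-mediated cleavage of an aryl silyl ether is fast at 0 °C, and buffering TBAF with acetic acid keeps the medium near neutral so that neither the methyl ester nor the acid- and base-sensitive ortho-hydroxystyryl carbinol is disturbed.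

Step 6
Reactants: 12 (S)-3-hydroxybutanoic acid; 13 acetyl chloride
Product: 14 (S)-3-acetoxybutanoic acid
Conditions: AcCl (2.5 equiv), CH2Cl2, 0 °C → rt; volatiles removed in vacuo
Reagents that add atoms: acetyl chloride 13, CC(=O)Cl
Why: Base-free O-acetylation of a hydroxy acid with acetyl chloride acylates the hydroxyl group and not the carboxyl group, and since no bond to C3 is touched the (S) configuration bought with 12 is retained.

Step 7
Reactants: 11 methyl (E)-3-[4-hydroxy-3-[(E)-3-hydroxy-3-methylbut-1-enyl]phenyl]acrylate; 14 (S)-3-acetoxybutanoic acid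
Product: 15 methyl (E)-3-[4-[(S)-3-acetoxybutanoyloxy]-3-[(E)-3-hydroxy-3-methylbut-1-enyl]phenyl]acrylate (CNP0325017.1)
Conditions: DIC (1.2 equiv), DMAP (0.1 equiv), CH2Cl2, 0 °C → rt
Reagents that add atoms: none
Why: Steglich esterification (carbodiimide activation with catalytic DMAP) acylates the phenol, which is far more reactive toward the activated acid than the hindered tertiary alcohol, while the stereocentre sits β to the carbonyl without an acidic hydrogen and is carried over unchanged from 14, and low temperature with little DMAP limits β-elimination of acetate.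

Compound list
1 | 5-bromosalicylaldehyde (5-bromo-2-hydroxybenzaldehyde) | O=Cc1cc(Br)ccc1O | starting material
2 | tert-butyldimethylsilyl chloride | CC(C)(C)[Si](C)(C)Cl | starting material
3 | 5-bromo-2-(tert-butyldimethylsilyloxy)benzaldehyde | O=Cc1cc(Br)ccc1O[Si](C)(C)C(C)(C)C | intermediate
4 | methyl (triphenylphosphoranylidene)acetate | COC(=O)C=P(c1ccccc1)(c1ccccc1)c1ccccc1 | starting material
5 | methyl (E)-3-[5-bromo-2-(tert-butyldimethylsilyloxy)phenyl]acrylate | COC(=O)/C=C/c1cc(Br)ccc1O[Si](C)(C)C(C)(C)C | intermediate
6 | methylmagnesium bromide | C[Mg]Br | starting material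
7 | (E)-4-[5-bromo-2-(tert-butyldimethylsilyloxy)phenyl]but-3-en-2-one (E-arylbutenone, not isolated) | CC(=O)/C=C/c1cc(Br)ccc1O[Si](C)(C)C(C)(C)C | intermediate
8 | (E)-4-[5-bromo-2-(tert-butyldimethylsilyloxy)phenyl]-2-methylbut-3-en-2-ol | CC(C)(O)/C=C/c1cc(Br)ccc1O[Si](C)(C)C(C)(C)C | intermediate
9 | methyl acrylate | COC(=O)C=C | starting material
10 | methyl (E)-3-[4-(tert-butyldimethylsilyloxy)-3-[(E)-3-hydroxy-3-methylbut-1-enyl]phenyl]acrylate | COC(=O)/C=C/c1ccc(O[Si](C)(C)C(C)(C)C)c(/C=C/C(C)(C)O)c1 | intermediate
11 | methyl (E)-3-[4-hydroxy-3-[(E)-3-hydroxy-3-methylbut-1-enyl]phenyl]acrylate | COC(=O)/C=C/c1ccc(O)c(/C=C/C(C)(C)O)c1 | intermediate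
12 | (S)-3-hydroxybutanoic acid | OC(=O)C[C@H](C)O | starting material
13 | acetyl chloride | CC(=O)Cl | starting material
14 | (S)-3-acetoxybutanoic acid | OC(=O)C[C@H](C)OC(C)=O | intermediate
15 | methyl (E)-3-[4-[(S)-3-acetoxybutanoyloxy]-3-[(E)-3-hydroxy-3-methylbut-1-enyl]phenyl]acrylate | COC(=O)/C=C/c1ccc(OC(=O)C[C@H](C)OC(C)=O)c(/C=C/C(C)(C)O)c1 | target

Total step count: 7. Longest linear sequence: 6 steps (steps 1, 2, 3, 4, 5 and 7); step 6 is a one-step side branch.

Steps most likely to fail

Step 3 (key step). The methyl reagent may add in a conjugate sense, the second addition may stall because ketone 7 is enolised, or the silyl ether may be attacked. The fallback makes the carbinol without any carbonyl addition. It sets out from aldehyde 3, which is methylenated (Ph3PCH3Br, NaN(SiMe3)2, THF, −78 → 0 °C) to tert-butyl(4-bromo-2-vinylphenoxy)dimethylsilane F1. Olefin cross-metathesis of this styrene with an excess of commercial 2-methylbut-3-en-2-ol (second-generation Hoveyda–Grubbs catalyst, RuCl2(H2IMes)(=CH–C6H4-2-OiPr), CH2Cl2, 40 °C) should then give the E-alkene with loss of ethylene, the bulky carbinol terminus enforcing E geometry. The route is rejoined at 8.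

Step 4. Oxidative addition at the electron-rich ring may be slow, the internal alkene may insert in competition, or the silyl group may be lost under base and warming. The fallback avoids palladium. It sets out from bromide 8, which is treated with n-BuLi (2.2 equiv, THF, −78 °C; the first equivalent only forms the lithium alkoxide) for bromine–lithium exchange. The aryllithium is quenched with DMF to give (E)-4-(tert-butyldimethylsilyloxy)-3-(3-hydroxy-3-methylbut-1-enyl)benzaldehyde F2. E-selective Wittig olefination of this aldehyde with ylide 4 (toluene, 60 °C) returns to the route at 10.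

Step 7. The activated β-acetoxy acid may lose acetic acid to give a crotonate ester, or may rearrange to an unreactive N-acylurea before the phenol is acylated. The fallback carries the β-oxygen through the coupling as a silyl ether and acetylates last. It sets out from 12 and 11 and returns at 15:
- 12 is silylated (TESCl, imidazole, DMF) to triethylsilyl (S)-3-(triethylsilyloxy)butanoate F3.
- The silyl ester of this compound is cleaved selectively by brief stirring with K2CO3 in MeOH/H2O at 0 °C to give (S)-3-(triethylsilyloxy)butanoic acid F4.
- DIC/DMAP coupling of this acid with phenol 11 gives methyl (E)-3-[4-[(S)-3-(triethylsilyloxy)butanoyloxy]-3-[(E)-3-hydroxy-3-methylbut-1-enyl]phenyl]acrylate F5, whose acyl donor has no β-leaving group.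
- HF·pyridine buffered with pyridine (THF, 0 °C) frees the secondary alcohol to give methyl (E)-3-[4-[(S)-3-hydroxybutanoyloxy]-3-[(E)-3-hydroxy-3-methylbut-1-enyl]phenyl]acrylate F6.
- Ac2O in pyridine at 0 °C acetylates only this secondary hydroxyl, not the tertiary one, to give 15.

Further compounds
F1 | step 3 | tert-butyl(4-bromo-2-vinylphenoxy)dimethylsilane | C=Cc1cc(Br)ccc1O[Si](C)(C)C(C)(C)C
F2 | step 4 | (E)-4-(tert-butyldimethylsilyloxy)-3-(3-hydroxy-3-methylbut-1-enyl)benzaldehyde | O=Cc1ccc(O[Si](C)(C)C(C)(C)C)c(/C=C/C(C)(C)O)c1
F3 | step 7 | triethylsilyl (S)-3-(triethylsilyloxy)butanoate | CC[Si](CC)(CC)OC(=O)C[C@H](C)O[Si](CC)(CC)CC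
F4 | step 7 | (S)-3-(triethylsilyloxy)butanoic acid | OC(=O)C[C@H](C)O[Si](CC)(CC)CC
F5 | step 7 | methyl (E)-3-[4-[(S)-3-(triethylsilyloxy)butanoyloxy]-3-[(E)-3-hydroxy-3-methylbut-1-enyl]phenyl]acrylate | COC(=O)/C=C/c1ccc(OC(=O)C[C@H](C)O[Si](CC)(CC)CC)c(/C=C/C(C)(C)O)c1
F6 | step 7 | methyl (E)-3-[4-[(S)-3-hydroxybutanoyloxy]-3-[(E)-3-hydroxy-3-methylbut-1-enyl]phenyl]acrylate | COC(=O)/C=C/c1ccc(OC(=O)C[C@H](C)O)c(/C=C/C(C)(C)O)c1
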